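**Retrosynthetic overview**
- Target: briarane with ring A (cyclohexenone C1/C14/C13/C12/C11/C10), ten-membered ring B (C1–C10) and a γ-lactone (C7–O–C19–C17–C8).
- C11–OH/C12=O come from oxidation of a ring A 12-ethoxy-11,13-diene; that diene comes from the ring B lactone 26 (C1 vinyl, C10 isopropenyl) and ethoxyacetylene by a ruthenium carbene cascade that forms C13=C14 and C11–C12 together.
- Enabling feature: in ring A the unit C12–C13 is bonded only to C11 and C14, and the other four ring atoms C14–C1–C10–C11 sit on ring B as a 1,5-diene (quaternary C1 with vinyl, C10 with isopropenyl), the typical product of a [3,3] shift; the C12 oxygen arrives on the alkyne.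
- γ-Lactone: SmI2 Reformatsky closure of a C7 2-bromopropanoate onto a C8 ketone. Ring B: dianionic Ireland–Claisen ring contraction (C1–C10) of a 14-membered β-hydroxy lactone, itself closed by acrylate ring-closing metathesis after a B-alkyl Suzuki coupling (C4–C5).
- Ring order: temporary 14-membered lactone → ring B → γ-lactone → ring A last.

Key step: step 23

Remark: atoms carry briarane numbers (C1–C20); C1′ is the extra allylic carbon that ends as ethene in step 23. The C8 configuration in 8–21 is without consequence (C8 becomes a ketone in step 18). Compounds 20–22 are mixtures at the bromine-bearing carbon, which is drawn without configuration. Ligand and borane antipodes are named as expected from the usual models and would be confirmed on the first intermediate.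

**Step 1**
Reactants: 1 (E)-4-acetoxy-2-methylbut-2-enal
Product: 2 (2E,4R)-4-hydroxy-3-methylhexa-2,5-dien-1-yl acetate
Conditions: (CH2=CH)2Zn (from CH2=CHMgBr, ZnCl2), (+)-MIB (3-exo-morpholinoisoborneol, 5 mol%), toluene/THF, −30 °C
Reagents that add atoms: divinylzinc (C=C[Zn]C=C)
Why: Catalytic asymmetric vinylzinc 1,2-addition to an enal; the chiral zinc amino-alkoxide selects the aldehyde face and should set C2 (4R here), while the acetate is inert to organozinc.

**Step 2**
Reactants: 2 (2E,4R)-4-hydroxy-3-methylhexa-2,5-dien-1-yl acetate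
Product: 3 C2 tert-butyldimethylsilyl ether of 2
Conditions: TBSCl, imidazole, DMF, rt
Reagents that add atoms: tert-butyldimethylsilyl chloride (CC(C)(C)[Si](C)(C)Cl)
Why: Standard silylation of the only free hydroxyl; no stereocenter is touched.

**Step 3**
Reactants: 3 C2 silyl ether acetate
Product: 4 (2E,4R)-4-(tert-butyldimethylsilyloxy)-3-methylhexa-2,5-dien-1-ol
Conditions: K2CO3 (cat.), MeOH, 0 °C
Reagents that add atoms: none
Why: Methanolysis of the primary allylic acetate frees C1′–OH; the silyl ether should survive.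

**Step 4**
Reactants: 5 but-2-yn-1-ol
Product: 6 (Z)-3-iodobut-2-en-1-ol
Conditions: NaAlH2(OCH2CH2OMe)2, THF, 0 °C; then I2, −78 → 0 °C
Reagents that add atoms: iodine (I-I)
Why: Hydroxyl-directed trans-hydroalumination of the propargylic alcohol followed by iodinolysis with retention should give the Z vinyl iodide, which fixes the later C5=C6 geometry.

**Step 5**
Reactants: 6 (Z)-3-iodobut-2-en-1-ol
Product: 7 (Z)-3-iodobut-2-enal
Conditions: MnO2, CH2Cl2, rt, dark
Reagents that add atoms: none
Why: Allylic oxidation with MnO2 under neutral conditions should keep the Z geometry.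

**Step 6**
Reactants: 7 (Z)-3-iodobut-2-enal
Product: 8 (3S,4S,5Z)-6-iodo-3-(4-methoxybenzyloxy)hepta-1,5-dien-4-ol
Conditions: allyl 4-methoxybenzyl ether, sec-BuLi, THF, −78 °C; (+)-Ipc2BOMe (from (−)-α-pinene); BF3·OEt2; then 7, −78 °C; NaOH, H2O2
Reagents that add atoms: allyl 4-methoxybenzyl ether (C=CCOCc1ccc(OC)cc1)
Why: Asymmetric (Z)-γ-alkoxyallylboration through a closed chair transition state should give the syn diol monoether; the isopinocampheyl groups choose the aldehyde face and so set C7.

**Step 7**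
Reactants: 8 iodo dienol
Product: 9 C7 triethylsilyl ether of 8
Conditions: TESCl, imidazole, CH2Cl2, 0 °C
Reagents that add atoms: chlorotriethylsilane (CC[Si](CC)(CC)Cl)
Why: Routine silylation of the secondary alcohol with a group that can later be removed beside the C2 silyl ether.

**Step 8**
Reactants: 4 West dienol; 9 vinyl iodide
Product: 11 seco alcohol (C1′–OH, 2-OTBS, 7-OTES, 8-OPMB, C9 vinyl, 5Z), via alkylborane 10 (not isolated)
Conditions: 9-BBN (2.2 equiv), THF, 0 °C → rt; then H2O, Cs2CO3, 9, Pd(dppf)Cl2 (5 mol%), AsPh3, DMF, rt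
Reagents that add atoms: 9-borabicyclo[3.3.1]nonane (B1C2CCCC1CCC2)
Why: 9-BBN hydroborates only the monosubstituted alkene of 4 (its boron is carried by 10 only), and the B-alkyl Suzuki–Miyaura coupling with the vinyl iodide forms C4–C5 with retention of the Z geometry.

**Step 9**
Reactants: 11 seco alcohol
Product: 12 C1′ acrylate of 11
Conditions: acryloyl chloride, i-Pr2NEt, CH2Cl2, −78 → 0 °C
Reagents that add atoms: acryloyl chloride (C=CC(=O)Cl)
Why: Acylation of the only free (primary allylic) hydroxyl brings in C10 and C11.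

**Step 10**
Reactants: 12 acrylate
Product: 13 14-membered (E)-enoate macrolactone (ring C11–O–C1′–C14=C1–C2…C9=C10)
Conditions: second-generation Grubbs catalyst (10 mol%), CH2Cl2 (1 mM), reflux
Reagents that add atoms: none
Why: Ring-closing metathesis between the acrylate and the only other monosubstituted alkene; the trisubstituted alkenes should not take part, and the large ring should form as the E enoate.

**Step 11**
Reactants: 13 macrocyclic enoate
Product: 15 (9R)-β-hydroxy macrolactone, via C9 pinacol boronate 14 (not isolated)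
Conditions: CuCl (5 mol%), NaOt-Bu, Josiphos-type ligand (antipode for 9R), B2pin2, MeOH, THF, rt; then NaBO3·4H2O, THF/H2O
Reagents that add atoms: bis(pinacolato)diboron (CC1(C)OB(OC1(C)C)B1OC(C)(C)C(C)(C)O1); sodium perborate (B(=O)O[O-].[Na+])
Why: Copper-catalysed conjugate borylation of the enoate with ligand-controlled facial selectivity sets C9 and the C–B oxidation proceeds with retention; the diboron reagent supplies the boryl group of 14 and perborate the C9 oxygen of 15.

**Step 12**
Reactants: 15 β-hydroxy macrolactone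
Product: 16 ring B acid (C1: methyl and vinyl; C10: CO2H; 9-OH; 2-OTBS; 7-OTES; 8-OPMB; 5Z)
Conditions: LDA (3.2 equiv), THF, −78 → 50 °C; cold dilute aq. HCl (to pH 4)
Reagents that add atoms: none
Why: Dianionic Ireland–Claisen ring contraction: the lithium chelate between the C9 alkoxide and the enolate oxygen fixes the enolate geometry and should direct C1 onto C10 anti to C8 (10S, as in alkylations of chelated β-alkoxide enolates), while a chair transition state with the E C14=C1 alkene should place methyl and vinyl at C1 as required (1S).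

**Step 13**
Reactants: 16 ring B acid
Product: 17 C10 acetyl compound (C11 methyl ketone, 9-OH)
Conditions: MeLi (5 equiv), THF, 0 °C; aq. NH4Cl
Reagents that add atoms: methyllithium ([Li]C)
Why: Addition of methyllithium to the lithium carboxylate stops at the gem-diolate and should give the methyl ketone (C20 introduced) on work-up.

**Step 14**
Reactants: 17 hydroxy ketone
Product: 18 9-acetate
Conditions: Ac2O, pyridine, DMAP (cat.), CH2Cl2, 0 °C
Reagents that add atoms: acetic anhydride (CC(=O)OC(C)=O)
Why: Acetylation of the only free hydroxyl installs the C9 acetate of the target; low temperature limits β-elimination.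

**Step 15**
Reactants: 18 acetate
Product: 19 C7 alcohol
Conditions: PPTS, MeOH/CH2Cl2, 0 °C
Reagents that add atoms: none
Why: Mild acid methanolysis should remove the allylic triethylsilyl ether and leave the hindered tert-butyldimethylsilyl ether and the PMB ether.

**Step 16**
Reactants: 19 C7 alcohol
Product: 20 C7 2-bromopropanoate
Conditions: 2-bromopropanoyl bromide, pyridine, CH2Cl2, −20 °C
Reagents that add atoms: 2-bromopropanoyl bromide (CC(Br)C(=O)Br)
Why: Acylation of the only free hydroxyl attaches C17–C19 through O7.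

**Step 17**
Reactants: 20 bromo ester
Product: 21 C8 alcohol
Conditions: DDQ, CH2Cl2/pH 7 buffer, 0 °C
Reagents that add atoms: none
Why: Oxidative cleavage of the PMB ether frees C8–OH; the product is used at once to avoid acyl migration.

**Step 18**
Reactants: 21 C8 alcohol
Product: 22 C8 ketone
Conditions: Dess–Martin periodinane, NaHCO3, CH2Cl2, 0 °C
Reagents that add atoms: none
Why: Buffered oxidation of the secondary alcohol should give the ketone without epimerizing C7 or C9.

**Step 19**
Reactants: 22 keto bromo ester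
Product: 23 γ-lactone with 8-OH (C10 acetyl, C1 vinyl, 2-OTBS, 9-OAc)
Conditions: SmI2 (2.2 equiv, slow addition), THF, −78 °C; aq. NH4Cl
Reagents that add atoms: none
Why: Intramolecular samarium Reformatsky reaction: the tethered samarium enolate should attack the C8 ketone with the C9 branch turned away from C6, so that 8-OH ends cis to C6, and the chelated arrangement of enolate and ketone should place the C17 methyl trans to the C9 branch under kinetic control.

**Step 20**
Reactants: 23 silyl ether lactone
Product: 24 C2 alcohol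
Conditions: HF·pyridine, THF/pyridine, 0 °C → rt
Reagents that add atoms: none
Why: Fluoride cleavage of the last silyl ether; esters, lactone and tertiary alcohol should tolerate the buffered reagent.

**Step 21**
Reactants: 24 C2 alcohol
Product: 25 C2 butanoate
Conditions: butyric anhydride, pyridine, DMAP (cat.), CH2Cl2, 0 °C → rt
Reagents that add atoms: butyric anhydride (CCCC(=O)OC(=O)CCC)
Why: The secondary C2 alcohol is acylated while the tertiary C8 alcohol should stay free.

**Step 22**
Reactants: 25 methyl ketone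
Product: 26 C10 isopropenyl compound (1,5-diene precursor)
Conditions: Zn, CH2Br2, TiCl4, THF/CH2Cl2, 0 °C → rt
Reagents that add atoms: dibromomethane (BrCBr)
Why: Takai–Lombardo methylenation is non-basic and ketone-selective, so the β-acetoxy ketone should be converted without elimination and the esters and lactone left alone.

**Step 23**
Reactants: 26 C1 vinyl/C10 isopropenyl lactone; 27 ethoxyacetylene
Product: 28 ring A 12-ethoxy-11,13-diene
Conditions: 27 (3 equiv, syringe pump), second-generation Hoveyda–Grubbs catalyst (15 mol%), toluene (5 mM), 60 °C, argon purge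
Reagents that add atoms: none
Why: Proposed new method: the ruthenium methylidene first exchanges with the monosubstituted C1 vinyl group, the resulting alkylidene adds to the unsubstituted, nucleophilic carbon C13 of ethoxyacetylene to give C13=C14 and an α-ethoxy vinylcarbene at C12, and this carbene closes ring A by metathesis onto the C10 isopropenyl group (C11=C12), so that the two terminal CH2 groups leave as ethene. The closest known reaction types are the tandem cross enyne metathesis/ring-closing metathesis of terminal alkynes with 1,5-dienes to 2-substituted cyclohexa-1,3-dienes and the ring-closing enyne metathesis of siloxy- and alkoxyalkynes to 2-oxygenated 1,3-dienes; untested here are an alkynyl ether as the intermolecular partner and a 1,1-disubstituted terminating alkene that makes a tetrasubstituted enol ether. Ring A closes as a six-membered ring in a ring-closing metathesis of the C12 carbene with the isopropenyl alkene, and no stereocenter is formed (C1 and C10 are already fixed, C11 follows in step 24). The step needs regioselectivity in the alkyne insertion, which the polarization of the ynol ether and the bulk of the neopentyl alkylidene should secure, and the Z geometry at C13=C14: only the Z vinylcarbene can cyclize, and the E isomer should be recycled by reversible cross metathesis while irreversible ring closure drains the Z isomer. It also needs chemoselectivity, which the substrate provides because direct closure of vinyl onto isopropenyl would give a cyclobutene and the trisubstituted C5=C6 alkene is inert. The trans arrangement of the two alkenyl groups on C1 and C10 holds them gauche, so the closure is entropically easy.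

**Step 24**
Reactants: 28 ethoxy diene
Product: 30 target (CNP0346936.2), via ethoxy epoxide 29 (not isolated)
Conditions: dimethyldioxirane, acetone/CH2Cl2, −78 °C; then H2O, pH 7 buffer, 0 °C
Reagents that add atoms: dimethyldioxirane (CC1(C)OO1); water (O)
Why: Rubottom-type oxidation: the tetrasubstituted enol ether C11=C12 is the most electron-rich alkene and should be epoxidized on the face anti to the C9 branch on C10 (cis to H-10), which sets C11; hydrolysis of the alkoxy epoxide gives the α′-hydroxy enone.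

**Compound list**
1 | (E)-4-acetoxy-2-methylbut-2-enal | CC(=O)OC/C=C(\C)C=O | starting material
2 | (2E,4R)-4-hydroxy-3-methylhexa-2,5-dien-1-yl acetate | CC(=O)OC/C=C(\C)[C@H](O)C=C | intermediate
3 | (2E,4R)-4-(tert-butyldimethylsilyloxy)-3-methylhexa-2,5-dien-1-yl acetate | CC(=O)OC/C=C(\C)[C@H](O[Si](C)(C)C(C)(C)C)C=C | intermediate
4 | (2E,4R)-4-(tert-butyldimethylsilyloxy)-3-methylhexa-2,5-dien-1-ol | OC/C=C(\C)[C@H](O[Si](C)(C)C(C)(C)C)C=C | intermediate
5 | but-2-yn-1-ol | CC#CCO | starting material
6 | (Z)-3-iodobut-2-en-1-ol | C/C(I)=C/CO | intermediate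
7 | (Z)-3-iodobut-2-enal | C/C(I)=C/C=O | intermediate
8 | (3S,4S,5Z)-6-iodo-3-(4-methoxybenzyloxy)hepta-1,5-dien-4-ol | C/C(I)=C/[C@H](O)[C@@H](OCc1ccc(OC)cc1)C=C | intermediate
9 | triethylsilyl ether of 8 (C7–OTES) | C/C(I)=C/[C@H](O[Si](CC)(CC)CC)[C@@H](OCc1ccc(OC)cc1)C=C | intermediate
10 | alkylborane from 4 (9-BBN on C4 and on the C1′ oxygen) | O(B1C2CCCC1CCC2)C/C=C(\C)[C@H](O[Si](C)(C)C(C)(C)C)CCB1C2CCCC1CCC2 | intermediate (not isolated)
11 | seco alcohol, (2E,4R,7Z,9S,10S)-4-(TBSO)-10-(PMBO)-3,7-dimethyl-9-(TESO)dodeca-2,7,11-trien-1-ol | OC/C=C(\C)[C@H](O[Si](C)(C)C(C)(C)C)CC/C(C)=C\[C@H](O[Si](CC)(CC)CC)[C@@H](OCc1ccc(OC)cc1)C=C | intermediate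
12 | acrylate of 11 | C=CC(=O)OC/C=C(\C)[C@H](O[Si](C)(C)C(C)(C)C)CC/C(C)=C\[C@H](O[Si](CC)(CC)CC)[C@@H](OCc1ccc(OC)cc1)C=C | intermediate
13 | 14-membered (9E)-enoate macrolactone | O=C1OC/C=C(\C)[C@H](O[Si](C)(C)C(C)(C)C)CC/C(C)=C\[C@H](O[Si](CC)(CC)CC)[C@@H](OCc2ccc(OC)cc2)/C=C/1 | intermediate
14 | C9 pinacol boronate of the saturated macrolactone | O=C1OC/C=C(\C)[C@H](O[Si](C)(C)C(C)(C)C)CC/C(C)=C\[C@H](O[Si](CC)(CC)CC)[C@@H](OCc2ccc(OC)cc2)[C@H](B2OC(C)(C)C(C)(C)O2)C1 | intermediate (not isolated)
15 | (9R)-β-hydroxy macrolactone | O=C1OC/C=C(\C)[C@H](O[Si](C)(C)C(C)(C)C)CC/C(C)=C\[C@H](O[Si](CC)(CC)CC)[C@@H](OCc2ccc(OC)cc2)[C@H](O)C1 | intermediate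
16 | ring B acid (1-methyl, 1-vinyl, 10-CO2H, 9-OH, 2-OTBS, 7-OTES, 8-OPMB, 5Z) | C=C[C@]1(C)[C@H](O[Si](C)(C)C(C)(C)C)CC/C(C)=C\[C@H](O[Si](CC)(CC)CC)[C@@H](OCc2ccc(OC)cc2)[C@H](O)[C@H]1C(O)=O | intermediate
17 | C10 acetyl compound (9-OH) | C=C[C@]1(C)[C@H](O[Si](C)(C)C(C)(C)C)CC/C(C)=C\[C@H](O[Si](CC)(CC)CC)[C@@H](OCc2ccc(OC)cc2)[C@H](O)[C@H]1C(C)=O | intermediate
18 | 9-acetate of 17 | C=C[C@]1(C)[C@H](O[Si](C)(C)C(C)(C)C)CC/C(C)=C\[C@H](O[Si](CC)(CC)CC)[C@@H](OCc2ccc(OC)cc2)[C@H](OC(C)=O)[C@H]1C(C)=O | intermediate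
19 | C7 alcohol | C=C[C@]1(C)[C@H](O[Si](C)(C)C(C)(C)C)CC/C(C)=C\[C@H](O)[C@@H](OCc2ccc(OC)cc2)[C@H](OC(C)=O)[C@H]1C(C)=O | intermediate
20 | C7 2-bromopropanoate (both bromide epimers) | C=C[C@]1(C)[C@H](O[Si](C)(C)C(C)(C)C)CC/C(C)=C\[C@H](OC(=O)C(C)Br)[C@@H](OCc2ccc(OC)cc2)[C@H](OC(C)=O)[C@H]1C(C)=O | intermediate
21 | C8 alcohol | C=C[C@]1(C)[C@H](O[Si](C)(C)C(C)(C)C)CC/C(C)=C\[C@H](OC(=O)C(C)Br)[C@@H](O)[C@H](OC(C)=O)[C@H]1C(C)=O | intermediate
22 | C8 ketone | C=C[C@]1(C)[C@H](O[Si](C)(C)C(C)(C)C)CC/C(C)=C\[C@H](OC(=O)C(C)Br)C(=O)[C@H](OC(C)=O)[C@H]1C(C)=O | intermediate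
23 | γ-lactone with 8-OH (2-OTBS, 9-OAc, C10 acetyl, C1 vinyl) | C=C[C@]1(C)[C@H](O[Si](C)(C)C(C)(C)C)CC/C(C)=C\[C@@H]2OC(=O)[C@H](C)[C@@]2(O)[C@H](OC(C)=O)[C@H]1C(C)=O | intermediate
24 | C2 alcohol | C=C[C@]1(C)[C@H](O)CC/C(C)=C\[C@@H]2OC(=O)[C@H](C)[C@@]2(O)[C@H](OC(C)=O)[C@H]1C(C)=O | intermediate
25 | C2 butanoate (C10 acetyl) | C=C[C@]1(C)[C@H](OC(=O)CCC)CC/C(C)=C\[C@@H]2OC(=O)[C@H](C)[C@@]2(O)[C@H](OC(C)=O)[C@H]1C(C)=O | intermediate
26 | C10 isopropenyl, C1 vinyl lactone | C=C[C@]1(C)[C@H](OC(=O)CCC)CC/C(C)=C\[C@@H]2OC(=O)[C@H](C)[C@@]2(O)[C@H](OC(C)=O)[C@H]1C(C)=C | intermediate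
27 | ethoxyacetylene (ethoxyethyne) | CCOC#C | starting material
28 | ring A 12-ethoxy-11,13-diene | CCCC(=O)O[C@@H]1CC/C(C)=C\[C@@H]2OC(=O)[C@H](C)[C@@]2(O)[C@H](OC(C)=O)[C@@H]2[C@]1(C)C=CC(OCC)=C2C | intermediate
29 | 11,12-epoxide of 28 (12-ethoxy) | CCCC(=O)O[C@@H]1CC/C(C)=C\[C@@H]2OC(=O)[C@H](C)[C@@]2(O)[C@H](OC(C)=O)[C@@H]2[C@]1(C)C=C[C@@]3(OCC)O[C@@]23C | intermediate (not isolated)
30 | CNP0346936.2 | CCCC(=O)O[C@@H]1CC/C(C)=C\[C@@H]2OC(=O)[C@H](C)[C@@]2(O)[C@H](OC(C)=O)[C@@H]2[C@]1(C)C=CC(=O)[C@@]2(C)O | target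

**Step count and risks**
Total step count: 24. Longest linear sequence: 21 steps (steps 4–7, then 8–24).

Steps most likely to fail:

1. Step 23 (Proposed new method). What may go wrong: the alkylidene from the C1 vinyl group adds to the alkynyl ether but the vinylcarbene forms with E geometry or is intercepted intermolecularly, or the catalyst rests as an unreactive alkoxycarbene, so ring A does not close. Fallback with known chemistry: set out from 25. Add 1-lithio-1-methoxyallene (methoxyallene, n-BuLi, CeCl3, THF, −78 °C) to the C11 ketone; Felkin-type addition should give the 1-methoxyallenyl carbinol F1 and so form C11–C12. Hydrolyse the allenyl ether with dilute aqueous acid to the α′-hydroxy vinyl ketone F2. Close C13=C14 by ring-closing metathesis with the C1 vinyl group (second-generation Grubbs catalyst, CH2Cl2, reflux). This should give the enone directly and returns to the route at 30.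

2. Step 12. What may go wrong: the chelated dianion is protonated or eliminates instead of rearranging, or the macrocycle forces a boat transition state and the C1/C10 diastereomer results. Fallback: set out from 15. Silylate C9–OH (TMSCl, Et3N, CH2Cl2, 0 °C) to the C9 trimethylsilyl ether F3. Form the neutral (Z)-silyl ketene acetal F4 (C9 cis to the silyloxy group) with KN(SiMe3)2/TMSCl in THF–DMPU at −78 °C. Heat it in toluene at 90 °C; the Ireland–Claisen ring contraction of the silyl ketene acetal, controlled by ketene acetal geometry instead of the lithium chelate, should give the trimethylsilyl ester F5 of the ring B acid. Aqueous citric acid in methanol at 0 °C cleaves the silyl ester and the C9 trimethylsilyl ether and returns to the route at 16.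

3. Step 19. What may go wrong: SmI2 reductively cleaves the C7 or C9 acyloxy group next to the C8 ketone before the enolate adds. Fallback: set out from 19. Acylate C7–OH with acryloyl chloride (i-Pr2NEt, CH2Cl2, −78 °C) to the C7 acrylate F6. Cleave the PMB ether (DDQ, CH2Cl2/pH 7 buffer, 0 °C) to the C8 alcohol F7 and oxidise it (Dess–Martin periodinane, NaHCO3, CH2Cl2, 0 °C) to the keto acrylate F8. Run a copper hydride reductive aldol cyclization ([(Ph3P)CuH]6, toluene, −40 °C → rt); conjugate reduction gives the propanoate copper enolate without single-electron transfer, and this enolate adds to the C8 ketone within the tether. This returns to the route at 23.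

**Further compounds**
F1 | step 23 | 1-methoxyallenyl carbinol at C11 (from 25) | C=C[C@]1(C)[C@H](OC(=O)CCC)CC/C(C)=C\[C@@H]2OC(=O)[C@H](C)[C@@]2(O)[C@H](OC(C)=O)[C@H]1[C@](C)(O)C(OC)=C=C
F2 | step 23 | α′-hydroxy vinyl ketone (C11–OH, C12 ketone, C13=CH2) | C=C[C@]1(C)[C@H](OC(=O)CCC)CC/C(C)=C\[C@@H]2OC(=O)[C@H](C)[C@@]2(O)[C@H](OC(C)=O)[C@H]1[C@](C)(O)C(=O)C=C
F3 | step 12 | C9 trimethylsilyl ether of 15 | O=C1OC/C=C(\C)[C@H](O[Si](C)(C)C(C)(C)C)CC/C(C)=C\[C@H](O[Si](CC)(CC)CC)[C@@H](OCc2ccc(OC)cc2)[C@H](O[Si](C)(C)C)C1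
F4 | step 12 | (Z)-trimethylsilyl ketene acetal of F3 (C10=C11) | C[Si](C)(C)O/C1=C\[C@@H](O[Si](C)(C)C)[C@H](OCc2ccc(OC)cc2)[C@@H](O[Si](CC)(CC)CC)/C=C(/C)CC[C@@H](O[Si](C)(C)C(C)(C)C)/C(C)=C/CO1
F5 | step 12 | trimethylsilyl ester of the ring B acid with 9-OTMS | C=C[C@]1(C)[C@H](O[Si](C)(C)C(C)(C)C)CC/C(C)=C\[C@H](O[Si](CC)(CC)CC)[C@@H](OCc2ccc(OC)cc2)[C@H](O[Si](C)(C)C)[C@H]1C(=O)O[Si](C)(C)C
F6 | step 19 | C7 acrylate of 19 (8-OPMB) | C=C[C@]1(C)[C@H](O[Si](C)(C)C(C)(C)C)CC/C(C)=C\[C@H](OC(=O)C=C)[C@@H](OCc2ccc(OC)cc2)[C@H](OC(C)=O)[C@H]1C(C)=O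
F7 | step 19 | C7 acrylate with free C8 alcohol | C=C[C@]1(C)[C@H](O[Si](C)(C)C(C)(C)C)CC/C(C)=C\[C@H](OC(=O)C=C)[C@@H](O)[C@H](OC(C)=O)[C@H]1C(C)=O
F8 | step 19 | C7 acrylate of the C8 ketone | C=C[C@]1(C)[C@H](O[Si](C)(C)C(C)(C)C)CC/C(C)=C\[C@H](OC(=O)C=C)C(=O)[C@H](OC(C)=O)[C@H]1C(C)=O
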